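**Retrosynthetic overview**

- Unit A is the flavan that carries the methylene bridge at C8, unit B the one that carries it at C6. The target is reached by hydrogenolysis of its mono-benzyl ether on the unit B 7-hydroxyl.
- Feature used: the arene of unit A is a pentasubstituted phloroglucinol ring in which C8 (bridge carbon) lies between C7–OH and C8a–O1, with C4a, C5–OMe and C6–H completing the ring. This is the pattern a vinylketene and an alkynyl ether deliver when the two alkyne carbons become C8 and C8a.
- Key disconnection: a 3-methoxycyclobutenone tethered through O–CH(Ph)–CH2–CH2 to an alkynyl ether. Ring opening, tethered [2+2], ring opening and six-electron closure form C7–C8, C4a–C8a and C6–C7 and close the arene (ring A) and the pyran (ring C) of unit A in one operation.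
- The precursor comes from a dichlorovinyl ether carrying the cyclobutenone in masked form and a unit B benzylic bromide, joined by alkylation of the lithium alkynyl ether. The masked piece is built from (S)-3-chloro-1-phenylpropan-1-ol, methoxyacetylide, trichloroethylene and ketene.
- Unit B comes from phloroglucinol and (R)-3-chloro-1-phenylpropan-1-ol by directed lithiation/alkylation, Mitsunobu pyran closure with inversion and ortho-formylation directed by the 5-hydroxyl. Ring order: unit B pyran, cyclobutenone, then unit A arene and pyran together.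

Key step: step 23

Remark on the chemistry: a cyclobutenone does not survive the n-BuLi that converts a dichlorovinyl ether into a lithium alkynyl ether, and ketene cannot distinguish two alkynyl ethers. The cyclobutenone is therefore made first, carried through the organolithium step as the silyl ether of its allylic alcohol, and restored with MnO2. Because that mask is removed with fluoride, the unit B phenol is carried as a benzyl ether.

Assumption: ketene is supplied as a gas stream from an external generator (pyrolysis of acetone), and both enantiomers of 3-chloro-1-phenylpropan-1-ol are taken as commercial.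

**Route**

Step 1
Reactants: 1 (S)-3-chloro-1-phenylpropan-1-ol
Product: 2 (S)-tert-butyl(3-chloro-1-phenylpropoxy)dimethylsilane
Conditions: TBSCl, imidazole, DMF, 20 °C
Reagents that add atoms: tert-butyldimethylsilyl chloride, CC(C)(C)[Si](C)(C)Cl
Why: O-silylation of the secondary alcohol blocks oxetane closure in the coming acetylide alkylation and does not touch the C–O bond of the (S) stereocentre.

Step 2
Reactants: 2 (S)-tert-butyl(3-chloro-1-phenylpropoxy)dimethylsilane
Product: 3 (S)-tert-butyl(3-iodo-1-phenylpropoxy)dimethylsilane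
Conditions: NaI, acetone, reflux
Reagents that add atoms: sodium iodide, [Na+].[I-]
Why: Finkelstein exchange (SN2 at the primary carbon, driven by precipitation of NaCl) gives the iodide needed for acetylide alkylation.

Step 3
Reactants: 3 (S)-tert-butyl(3-iodo-1-phenylpropoxy)dimethylsilane; 4 chloroacetaldehyde dimethyl acetal
Product: 6 (S)-tert-butyl[(5-methoxy-1-phenylpent-4-yn-1-yl)oxy]dimethylsilane, via lithium methoxyacetylide 5 (not isolated)
Conditions: 4, LiNEt2 (3 equiv), THF, 0 °C; then 3, DMPU, −20 to 20 °C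
Reagents that add atoms: none
Why: twofold elimination from the chloroacetal gives the lithium alkoxyacetylide, which is alkylated by the unbranched primary iodide in a dipolar cosolvent (SN2 alkylation of an alkoxyacetylide).

Step 4
Reactants: 6 (S)-tert-butyl[(5-methoxy-1-phenylpent-4-yn-1-yl)oxy]dimethylsilane
Product: 7 (S)-5-methoxy-1-phenylpent-4-yn-1-ol
Conditions: Bu4NF, THF, 0 to 20 °C
Reagents that add atoms: none
Why: fluoride cleavage of the silyl ether frees the secondary alcohol under basic conditions that the acid-sensitive 1-methoxyalkyne tolerates.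

Step 5
Reactants: 7 (S)-5-methoxy-1-phenylpent-4-yn-1-ol; 8 trichloroethylene
Product: 9 {(1S)-1-[(E)-1,2-dichlorovinyloxy]-5-methoxypent-4-yn-1-yl}benzene
Conditions: KH, THF, 0 °C; then 8, −50 to 20 °C
Reagents that add atoms: none
Why: deprotonated 7 adds anti to dichloroacetylene formed in the flask from trichloroethylene (the trichloroethylene route to alkynyl ethers), giving an (E)-dichlorovinyl ether that is inert to ketene and serves as the latent second alkynyl ether; the stereocentre is retained because only the O–H bond reacts.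

Step 6
Reactants: 9 {(1S)-1-[(E)-1,2-dichlorovinyloxy]-5-methoxypent-4-yn-1-yl}benzene
Product: 10 2-{(3S)-3-[(E)-1,2-dichlorovinyloxy]-3-phenylpropyl}-3-methoxycyclobut-2-en-1-one
Conditions: ketene (gas stream), CH2Cl2, 0 to 20 °C
Reagents that add atoms: ketene, C=C=O
Why: thermal [2+2] cycloaddition of ketene to a 1-alkoxyalkyne is regioselective (ketene carbonyl carbon to the alkyl-bearing alkyne carbon) and gives the 3-methoxy-2-alkylcyclobutenone, while the electron-poor dichlorovinyl ether does not react.

Step 7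
Reactants: 10 2-{(3S)-3-[(E)-1,2-dichlorovinyloxy]-3-phenylpropyl}-3-methoxycyclobut-2-en-1-one
Product: 11 2-{(3S)-3-[(E)-1,2-dichlorovinyloxy]-3-phenylpropyl}-3-methoxycyclobut-2-en-1-ol (both epimers at C1 of the ring)
Conditions: i-Bu2AlH, CH2Cl2, −78 °C; KNaC4H4O6 (aq), Et3N
Reagents that add atoms: none
Why: 1,2-reduction of the vinylogous ester carbonyl removes the electrophile that n-BuLi would attack in step 20; the new carbinol stereocentre forms without control, both epimers are carried on, and it is erased in step 22.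

Step 8
Reactants: 11 2-{(3S)-3-[(E)-1,2-dichlorovinyloxy]-3-phenylpropyl}-3-methoxycyclobut-2-en-1-ol
Product: 12 tert-butyl{[2-{(3S)-3-[(E)-1,2-dichlorovinyloxy]-3-phenylpropyl}-3-methoxycyclobut-2-en-1-yl]oxy}dimethylsilane (both epimers)
Conditions: TBSCl, imidazole, DMF, 0 °C
Reagents that add atoms: tert-butyldimethylsilyl chloride, CC(C)(C)[Si](C)(C)Cl
Why: silylation under basic conditions protects the acid-labile 3-methoxy allylic alcohol as an ether that is inert to n-BuLi at −78 °C.

Step 9
Reactants: 13 phloroglucinol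
Product: 14 3,5-bis(methoxymethoxy)phenol
Conditions: MOMCl (2.0 equiv), i-Pr2NEt, DMF, 0 °C
Reagents that add atoms: chloromethyl methyl ether, COCCl
Why: statistical O-alkylation with two equivalents of the chloromethyl ether gives the bis-acetal, which is separated by chromatography from the recyclable mono- and tris-ethers.

Step 10
Reactants: 14 3,5-bis(methoxymethoxy)phenol
Product: 15 1-(benzyloxy)-3,5-bis(methoxymethoxy)benzene
Conditions: BnBr, K2CO3, acetone, 50 °C
Reagents that add atoms: benzyl bromide, BrCc1ccccc1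
Why: Williamson etherification of the remaining phenol installs a benzyl group that directs lithiation less strongly than the two acetals and survives fluoride and MnO2 later.

Step 11
Reactants: 16 (R)-3-chloro-1-phenylpropan-1-ol
Product: 17 (R)-tert-butyl(3-chloro-1-phenylpropoxy)dimethylsilane
Conditions: TBSCl, imidazole, DMF, 20 °C
Reagents that add atoms: tert-butyldimethylsilyl chloride, CC(C)(C)[Si](C)(C)Cl
Why: O-silylation protects the carbinol against the aryllithium of step 13 and keeps the (R) stereocentre intact.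

Step 12
Reactants: 17 (R)-tert-butyl(3-chloro-1-phenylpropoxy)dimethylsilane
Product: 18 (R)-tert-butyl(3-iodo-1-phenylpropoxy)dimethylsilane
Conditions: NaI, acetone, reflux
Reagents that add atoms: sodium iodide, [Na+].[I-]
Why: Finkelstein exchange gives the primary iodide needed for alkylation of a hindered aryllithium.

Step 13
Reactants: 15 1-(benzyloxy)-3,5-bis(methoxymethoxy)benzene; 18 (R)-tert-butyl(3-iodo-1-phenylpropoxy)dimethylsilane
Product: 20 (R)-{3-[4-(benzyloxy)-2,6-bis(methoxymethoxy)phenyl]-1-phenylpropoxy}(tert-butyl)dimethylsilane, via aryllithium 19 (not isolated)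
Conditions: 15, n-BuLi, THF, 0 °C; then 18, −78 to 20 °C
Reagents that add atoms: none
Why: directed ortho-metalation takes place at the carbon flanked by the two methoxymethoxy groups, and SN2 alkylation of the aryllithium by the primary iodide places the three-carbon chain on the future C4a without touching the carbinol stereocentre.

Step 14
Reactants: 20 (R)-{3-[4-(benzyloxy)-2,6-bis(methoxymethoxy)phenyl]-1-phenylpropoxy}(tert-butyl)dimethylsilane
Product: 21 5-(benzyloxy)-2-[(3R)-3-hydroxy-3-phenylpropyl]benzene-1,3-diol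
Conditions: HCl (1 M in MeOH), THF, 20 to 40 °C
Reagents that add atoms: none
Why: acid methanolysis removes both aryl acetals and the silyl ether, while the benzyl ether and the benzylic alcohol (plain phenyl, slow to ionise) are kept.

Step 15
Reactants: 21 5-(benzyloxy)-2-[(3R)-3-hydroxy-3-phenylpropyl]benzene-1,3-diol
Product: 22 (2S)-7-(benzyloxy)-2-phenylchroman-5-ol
Conditions: PPh3, DIAD, THF (0.02 M), 0 to 20 °C
Reagents that add atoms: none
Why: intramolecular Mitsunobu etherification closes the pyran ring of unit B by SN2 attack of either of the two equivalent phenols on the activated (R) carbinol, so inversion sets the (2S) centre and the second phenol remains as the 5-hydroxyl.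

Step 16
Reactants: 22 (2S)-7-(benzyloxy)-2-phenylchroman-5-ol
Product: 23 (2S)-7-(benzyloxy)-5-hydroxy-2-phenylchromane-6-carbaldehyde
Conditions: MgCl2, Et3N, (CH2O)n, MeCN, 80 °C
Reagents that add atoms: paraformaldehyde (as formaldehyde), C=O
Why: magnesium-mediated ortho-formylation delivers formaldehyde only to a position ortho to the free hydroxyl, and C6 is the only such free position (C8 is para), which fixes the site of the future bridge carbon.

Step 17
Reactants: 23 (2S)-7-(benzyloxy)-5-hydroxy-2-phenylchromane-6-carbaldehyde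
Product: 24 (2S)-7-(benzyloxy)-5-methoxy-2-phenylchromane-6-carbaldehyde
Conditions: MeI, K2CO3, DMF, 40 °C
Reagents that add atoms: iodomethane, CI
Why: Williamson methylation of the chelated phenol turns the directing 5-hydroxyl into the 5-methoxy group of unit B.

Step 18
Reactants: 24 (2S)-7-(benzyloxy)-5-methoxy-2-phenylchromane-6-carbaldehyde
Product: 25 [(2S)-7-(benzyloxy)-5-methoxy-2-phenylchroman-6-yl]methanol
Conditions: NaBH4, THF/MeOH, 0 °C
Reagents that add atoms: none
Why: hydride reduction of the aldehyde gives the benzylic alcohol under basic conditions that do not ionise it.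

Step 19
Reactants: 25 [(2S)-7-(benzyloxy)-5-methoxy-2-phenylchroman-6-yl]methanol
Product: 26 (2S)-7-(benzyloxy)-6-(bromomethyl)-5-methoxy-2-phenylchromane
Conditions: PBr3, Et2O, −20 °C; cold NaHCO3 (aq); used at once
Reagents that add atoms: phosphorus tribromide, BrP(Br)Br
Why: bromination of the benzylic alcohol through its phosphite ester proceeds at low temperature, and the bromide is kept cold and used immediately because the trioxygenated ring makes it prone to ionisation.

Step 20
Reactants: 12 tert-butyl{[2-{(3S)-3-[(E)-1,2-dichlorovinyloxy]-3-phenylpropyl}-3-methoxycyclobut-2-en-1-yl]oxy}dimethylsilane; 26 (2S)-7-(benzyloxy)-6-(bromomethyl)-5-methoxy-2-phenylchromane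
Product: 29 tert-butyl{[3-methoxy-2-{(3S)-3-phenyl-3-[(3-{(2S)-7-(benzyloxy)-5-methoxy-2-phenylchroman-6-yl}prop-1-yn-1-yl)oxy]propyl}cyclobut-2-en-1-yl]oxy}dimethylsilane, via chloroalkynyl ether 27 (not isolated), via lithium alkynyl ether 28 (not isolated)
Conditions: 12, n-BuLi (2.0 equiv), THF, −78 to −40 °C; then 26, DMPU, −78 to 0 °C
Reagents that add atoms: none
Why: n-BuLi eliminates HCl from the dichlorovinyl ether and exchanges the remaining chlorine for lithium, and the lithium alkynyl ether is alkylated at carbon by the reactive benzylic bromide (SN2), all below the temperature at which a secondary benzylic alkynyl ether undergoes retro-ene cleavage.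

Step 21
Reactants: 29 tert-butyl{[3-methoxy-2-{(3S)-3-phenyl-3-[(3-{(2S)-7-(benzyloxy)-5-methoxy-2-phenylchroman-6-yl}prop-1-yn-1-yl)oxy]propyl}cyclobut-2-en-1-yl]oxy}dimethylsilane
Product: 30 3-methoxy-2-{(3S)-3-phenyl-3-[(3-{(2S)-7-(benzyloxy)-5-methoxy-2-phenylchroman-6-yl}prop-1-yn-1-yl)oxy]propyl}cyclobut-2-en-1-ol (both epimers)
Conditions: Bu4NF·3H2O, THF, 0 °C
Reagents that add atoms: none
Why: fluoride cleaves the silyl ether while the water of the reagent protonates the alkoxide at once, and the benzyl ether, enol ether and alkynyl ether are inert to fluoride.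

Step 22
Reactants: 30 3-methoxy-2-{(3S)-3-phenyl-3-[(3-{(2S)-7-(benzyloxy)-5-methoxy-2-phenylchroman-6-yl}prop-1-yn-1-yl)oxy]propyl}cyclobut-2-en-1-ol
Product: 31 3-methoxy-2-{(3S)-3-phenyl-3-[(3-{(2S)-7-(benzyloxy)-5-methoxy-2-phenylchroman-6-yl}prop-1-yn-1-yl)oxy]propyl}cyclobut-2-en-1-one
Conditions: MnO2, CH2Cl2, 20 °C
Reagents that add atoms: none
Why: neutral oxidation of the electron-rich allylic alcohol restores the cyclobutenone at room temperature without touching the alkynyl ether and removes the uncontrolled carbinol centre.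

Step 23
Reactants: 31 3-methoxy-2-{(3S)-3-phenyl-3-[(3-{(2S)-7-(benzyloxy)-5-methoxy-2-phenylchroman-6-yl}prop-1-yn-1-yl)oxy]propyl}cyclobut-2-en-1-one
Product: 36 (2S)-8-{[(2S)-7-(benzyloxy)-5-methoxy-2-phenylchroman-6-yl]methyl}-5-methoxy-2-phenylchroman-7-ol, via vinylketene 32 (not isolated), via fused 2-vinylcyclobutenone 33 (not isolated), via dienylketene 34 (not isolated), via cyclohexadienone 35 (not isolated)
Conditions: hν (254 nm, quartz), degassed MeCN (0.005 M), 5 to 10 °C; then 80 °C in the dark
Reagents that add atoms: none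
Why: Proposed new method: light opens cyclobutenone 31 in a four-electron electrocyclic step to vinylketene 32, whose electrophilic carbonyl carbon bonds to the nucleophilic distal carbon of the tethered alkynyl ether while its alpha carbon bonds to the oxygen-bearing alkyne carbon, giving 2-vinylcyclobutenone 33; warming opens 33 to dienylketene 34, which closes by six-electron electrocyclisation to cyclohexadienone 35 and tautomerises to phenol 36. The closest known reaction types are the intermolecular benzannulation of cyclobutenones with alkynyl ethers (Danheiser benzannulation, including its photochemical variant) and the intramolecular [2+2] cycloaddition of tethered ketenes. The pyran ring of unit A closes in the [2+2] step through the four-atom O–CH(Ph)–CH2–CH2 tether (six-membered ring fused to the new cyclobutenone, bond C4a–C8a, with C7–C8 formed in the same event), and the arene closes by the six-electron electrocyclisation (bond C6–C7) followed by enolisation. No stereocentre remains from the step: the quaternary ring-fusion carbon of 33 becomes the aromatic C4a, and C2 is carried unchanged from 1. The step needs regioselectivity, which the polarity of ketene and alkynyl ether and the tether direct the same way, and a cis arrangement of ketenyl and vinyl groups for ring closure, which the endocyclic double bond of the dihydropyran in 34 enforces. It also needs the secondary benzylic alkynyl ether to survive until it is consumed, which is why the vinylketene is generated with light at 5 to 10 °C and heat is applied only afterwards.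

Step 24
Reactants: 36 (2S)-8-{[(2S)-7-(benzyloxy)-5-methoxy-2-phenylchroman-6-yl]methyl}-5-methoxy-2-phenylchroman-7-ol
Product: 37 (2S)-8-{[(2S)-7-hydroxy-5-methoxy-2-phenylchroman-6-yl]methyl}-5-methoxy-2-phenylchroman-7-ol
Conditions: H2 (1 atm), Pd/C, EtOAc/MeOH, 20 °C
Reagents that add atoms: none
Why: hydrogenolysis cleaves the aryl benzyl ether, while the cyclic benzylic ethers of the two flavan units and the diarylmethane are much slower to cleave under neutral conditions, so stopping after one equivalent of hydrogen should give the target.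

**Compound list**

1 | (S)-3-chloro-1-phenylpropan-1-ol | ClCC[C@@H](c1ccccc1)O | starting material
2 | (S)-tert-butyl(3-chloro-1-phenylpropoxy)dimethylsilane | ClCC[C@@H](c1ccccc1)O[Si](C)(C)C(C)(C)C | intermediate
3 | (S)-tert-butyl(3-iodo-1-phenylpropoxy)dimethylsilane | ICC[C@@H](c1ccccc1)O[Si](C)(C)C(C)(C)C | intermediate
4 | chloroacetaldehyde dimethyl acetal | COC(CCl)OC | starting material
5 | lithium methoxyacetylide (formed in the flask) | [Li]C#COC | intermediate
6 | (S)-tert-butyl[(5-methoxy-1-phenylpent-4-yn-1-yl)oxy]dimethylsilane | COC#CCC[C@@H](c1ccccc1)O[Si](C)(C)C(C)(C)C | intermediate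
7 | (S)-5-methoxy-1-phenylpent-4-yn-1-ol | COC#CCC[C@@H](c1ccccc1)O | intermediate
8 | trichloroethylene | ClC=C(Cl)Cl | starting material
9 | {(1S)-1-[(E)-1,2-dichlorovinyloxy]-5-methoxypent-4-yn-1-yl}benzene | COC#CCC[C@@H](c1ccccc1)O/C(Cl)=C\Cl | intermediate
10 | 2-{(3S)-3-[(E)-1,2-dichlorovinyloxy]-3-phenylpropyl}-3-methoxycyclobut-2-en-1-one | O=C1CC(OC)=C1CC[C@@H](c1ccccc1)O/C(Cl)=C\Cl | intermediate
11 | 2-{(3S)-3-[(E)-1,2-dichlorovinyloxy]-3-phenylpropyl}-3-methoxycyclobut-2-en-1-ol, both ring-carbinol epimers | OC1CC(OC)=C1CC[C@@H](c1ccccc1)O/C(Cl)=C\Cl | intermediate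
12 | tert-butyl{[2-{(3S)-3-[(E)-1,2-dichlorovinyloxy]-3-phenylpropyl}-3-methoxycyclobut-2-en-1-yl]oxy}dimethylsilane, both epimers | CC(C)(C)[Si](C)(C)OC1CC(OC)=C1CC[C@@H](c1ccccc1)O/C(Cl)=C\Cl | intermediate
13 | phloroglucinol | Oc1cc(O)cc(O)c1 | starting material
14 | 3,5-bis(methoxymethoxy)phenol | COCOc1cc(O)cc(OCOC)c1 | intermediate
15 | 1-(benzyloxy)-3,5-bis(methoxymethoxy)benzene | COCOc1cc(OCc2ccccc2)cc(OCOC)c1 | intermediate
16 | (R)-3-chloro-1-phenylpropan-1-ol | ClCC[C@H](c1ccccc1)O | starting material
17 | (R)-tert-butyl(3-chloro-1-phenylpropoxy)dimethylsilane | ClCC[C@H](c1ccccc1)O[Si](C)(C)C(C)(C)C | intermediate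
18 | (R)-tert-butyl(3-iodo-1-phenylpropoxy)dimethylsilane | ICC[C@H](c1ccccc1)O[Si](C)(C)C(C)(C)C | intermediate
19 | [4-(benzyloxy)-2,6-bis(methoxymethoxy)phenyl]lithium (formed in the flask) | [Li]c1c(OCOC)cc(OCc2ccccc2)cc1OCOC | intermediate
20 | (R)-{3-[4-(benzyloxy)-2,6-bis(methoxymethoxy)phenyl]-1-phenylpropoxy}(tert-butyl)dimethylsilane | COCOc1cc(OCc2ccccc2)cc(OCOC)c1CC[C@H](c1ccccc1)O[Si](C)(C)C(C)(C)C | intermediate
21 | 5-(benzyloxy)-2-[(3R)-3-hydroxy-3-phenylpropyl]benzene-1,3-diol | Oc1cc(OCc2ccccc2)cc(O)c1CC[C@H](c1ccccc1)O | intermediate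
22 | (2S)-7-(benzyloxy)-2-phenylchroman-5-ol | Oc1cc(OCc2ccccc2)cc2c1CC[C@@H](c1ccccc1)O2 | intermediate
23 | (2S)-7-(benzyloxy)-5-hydroxy-2-phenylchromane-6-carbaldehyde | O=Cc1c(OCc2ccccc2)cc2c(c1O)CC[C@@H](c1ccccc1)O2 | intermediate
24 | (2S)-7-(benzyloxy)-5-methoxy-2-phenylchromane-6-carbaldehyde | O=Cc1c(OCc2ccccc2)cc2c(c1OC)CC[C@@H](c1ccccc1)O2 | intermediate
25 | [(2S)-7-(benzyloxy)-5-methoxy-2-phenylchroman-6-yl]methanol | OCc1c(OCc2ccccc2)cc2c(c1OC)CC[C@@H](c1ccccc1)O2 | intermediate
26 | (2S)-7-(benzyloxy)-6-(bromomethyl)-5-methoxy-2-phenylchromane | BrCc1c(OCc2ccccc2)cc2c(c1OC)CC[C@@H](c1ccccc1)O2 | intermediate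
27 | tert-butyl{[2-{(3S)-3-(chloroethynyloxy)-3-phenylpropyl}-3-methoxycyclobut-2-en-1-yl]oxy}dimethylsilane (formed in the flask) | CC(C)(C)[Si](C)(C)OC1CC(OC)=C1CC[C@@H](c1ccccc1)OC#CCl | intermediate
28 | lithium acetylide of the alkynyl ether, {[(1S)-3-{4-[(tert-butyldimethylsilyl)oxy]-2-methoxycyclobut-1-en-1-yl}-1-phenylpropoxy]ethynyl}lithium (formed in the flask) | CC(C)(C)[Si](C)(C)OC1CC(OC)=C1CC[C@@H](c1ccccc1)OC#C[Li] | intermediate
29 | tert-butyl{[3-methoxy-2-{(3S)-3-phenyl-3-[(3-{(2S)-7-(benzyloxy)-5-methoxy-2-phenylchroman-6-yl}prop-1-yn-1-yl)oxy]propyl}cyclobut-2-en-1-yl]oxy}dimethylsilane, both epimers | CC(C)(C)[Si](C)(C)OC1CC(OC)=C1CC[C@@H](c1ccccc1)OC#CCc1c(OCc2ccccc2)cc2c(c1OC)CC[C@@H](c1ccccc1)O2 | intermediate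
30 | 3-methoxy-2-{(3S)-3-phenyl-3-[(3-{(2S)-7-(benzyloxy)-5-methoxy-2-phenylchroman-6-yl}prop-1-yn-1-yl)oxy]propyl}cyclobut-2-en-1-ol, both epimers | OC1CC(OC)=C1CC[C@@H](c1ccccc1)OC#CCc1c(OCc2ccccc2)cc2c(c1OC)CC[C@@H](c1ccccc1)O2 | intermediate
31 | 3-methoxy-2-{(3S)-3-phenyl-3-[(3-{(2S)-7-(benzyloxy)-5-methoxy-2-phenylchroman-6-yl}prop-1-yn-1-yl)oxy]propyl}cyclobut-2-en-1-one (key-step precursor) | O=C1CC(OC)=C1CC[C@@H](c1ccccc1)OC#CCc1c(OCc2ccccc2)cc2c(c1OC)CC[C@@H](c1ccccc1)O2 | intermediate
32 | vinylketene, (5S)-2-(1-methoxyvinyl)-5-phenyl-5-[(3-{(2S)-7-(benzyloxy)-5-methoxy-2-phenylchroman-6-yl}prop-1-yn-1-yl)oxy]pent-1-en-1-one (formed in the flask) | O=C=C(C(OC)=C)CC[C@@H](c1ccccc1)OC#CCc1c(OCc2ccccc2)cc2c(c1OC)CC[C@@H](c1ccccc1)O2 | intermediate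
33 | (3S)-8-{[(2S)-7-(benzyloxy)-5-methoxy-2-phenylchroman-6-yl]methyl}-6-(1-methoxyvinyl)-3-phenyl-2-oxabicyclo[4.2.0]oct-1(8)-en-7-one, both C6 epimers (formed in the flask) | O=C1C(Cc2c(OCc3ccccc3)cc3c(c2OC)CC[C@@H](c2ccccc2)O3)=C2O[C@H](c3ccccc3)CCC12C(OC)=C | intermediate
34 | dienylketene, 2-{[(2S)-7-(benzyloxy)-5-methoxy-2-phenylchroman-6-yl]methyl}-2-[(2S)-5-(1-methoxyvinyl)-2-phenyl-3,4-dihydro-2H-pyran-6-yl]ethen-1-one (formed in the flask) | O=C=C(Cc1c(OCc2ccccc2)cc2c(c1OC)CC[C@@H](c1ccccc1)O2)C1=C(C(OC)=C)CC[C@@H](c2ccccc2)O1 | intermediate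
35 | keto tautomer of 36, (2S)-8-{[(2S)-7-(benzyloxy)-5-methoxy-2-phenylchroman-6-yl]methyl}-5-methoxy-2-phenyl-3,4-dihydro-2H-chromen-7(6H)-one (formed in the flask) | O=C1CC(OC)=C2CC[C@@H](c3ccccc3)OC2=C1Cc1c(OCc2ccccc2)cc2c(c1OC)CC[C@@H](c1ccccc1)O2 | intermediate
36 | (2S)-8-{[(2S)-7-(benzyloxy)-5-methoxy-2-phenylchroman-6-yl]methyl}-5-methoxy-2-phenylchroman-7-ol (key-step product) | COc1cc(O)c(Cc2c(OCc3ccccc3)cc3c(c2OC)CC[C@@H](c2ccccc2)O3)c2c1CC[C@@H](c1ccccc1)O2 | intermediate
37 | (2S)-8-{[(2S)-7-hydroxy-5-methoxy-2-phenylchroman-6-yl]methyl}-5-methoxy-2-phenylchroman-7-ol (CNP0178097.1) | COc1cc(O)c(Cc2c(O)cc3c(c2OC)CC[C@@H](c2ccccc2)O3)c2c1CC[C@@H](c1ccccc1)O2 | target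

**Step count and risks**

Total step count: 24. Longest linear sequence: 14 steps (from 13 through steps 9, 10 and 13 to 24).

Steps most likely to fail:

Step 23 (labelled step). What may go wrong: the vinylketene may reclose or dimerise faster than it reaches the tethered alkyne through a strained bicyclic transition state. The arenes may also compete for the 254 nm light, and the secondary benzylic alkynyl ether may be lost by retro-ene cleavage or sigmatropic shift if heat is needed before it is consumed. Fallback by known chemistry, setting out from 22 and 25 and returning to the route at 36: 22 would be O-methylated (MeI, K2CO3, DMF) to (2S)-7-(benzyloxy)-5-methoxy-2-phenylchromane F1 and debenzylated (H2, Pd/C) to (2S)-5-methoxy-2-phenylchroman-7-ol F2. Acid-catalysed Friedel–Crafts benzylation of F2 (in excess) with alcohol 25 (Sc(OTf)3 cat., CH2Cl2, −20 °C) should attach the benzylic carbon at C8 of F2, the position between the free hydroxyl and the ring oxygen, to give 36, which continues with step 24. Attack at C6 of F2 is the competing process, and that isomer would have to be separated.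

Step 20. What may go wrong: ionisation and self-condensation of the electron-rich benzylic bromide before the C–C bond forms, or halogen–metal exchange on the bromide by residual n-BuLi. Fallback, setting out from 23 and 12 and returning at 29: the bromide is replaced by an ortho-quinone methide generated in the flask. 23 would be converted with Boc2O/DMAP into (2S)-7-(benzyloxy)-6-formyl-2-phenylchroman-5-yl tert-butyl carbonate F3 and reduced with BH3·THF to (2S)-7-(benzyloxy)-6-(hydroxymethyl)-2-phenylchroman-5-yl tert-butyl carbonate F4. F4 would be deprotonated with t-BuMgCl at −78 °C in the presence of 28 (made from 12 as in step 20). On warming to 0 °C, carbonate migration and loss of tert-butyl carbonate should unveil the ortho-quinone methide, to which 28 adds in conjugate fashion to give (2S)-7-(benzyloxy)-6-{3-[(1S)-3-{4-[(tert-butyldimethylsilyl)oxy]-2-methoxycyclobut-1-en-1-yl}-1-phenylpropoxy]prop-2-yn-1-yl}-2-phenylchroman-5-ol F5. O-Methylation of F5 (MeI, K2CO3, DMF, 20 °C) gives 29.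

Step 7. What may go wrong: ionisation of the 3-methoxy allylic alcohol with loss of methanol (transposition to a 2-alkylcyclobut-2-enone) during reduction, work-up or silylation. Fallback, setting out from 10 and returning at 31: the carbonyl is masked without reduction as a dimethyl ketal. O-Methylation of 10 with Me3OBF4 (CH2Cl2, 0 °C), followed in the same flask by NaOMe/MeOH, would give {(1S)-1-[(E)-1,2-dichlorovinyloxy]-3-(2,4,4-trimethoxycyclobut-1-en-1-yl)propyl}benzene F6. Treatment of F6 with n-BuLi and then 26 as in step 20 would give (2S)-7-(benzyloxy)-5-methoxy-2-phenyl-6-{3-[(1S)-1-phenyl-3-(2,4,4-trimethoxycyclobut-1-en-1-yl)propoxy]prop-2-yn-1-yl}chromane F7. Hydrolysis of this vinylogous ortho ester in pH 6 phosphate buffer/THF at 0 °C would give 31 directly, so that steps 8, 21 and 22 fall away.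

Further compounds
F1 | step 23 | (2S)-7-(benzyloxy)-5-methoxy-2-phenylchromane | COc1cc(OCc2ccccc2)cc2c1CC[C@@H](c1ccccc1)O2
F2 | step 23 | (2S)-5-methoxy-2-phenylchroman-7-ol | COc1cc(O)cc2c1CC[C@@H](c1ccccc1)O2
F3 | step 20 | (2S)-7-(benzyloxy)-6-formyl-2-phenylchroman-5-yl tert-butyl carbonate | CC(C)(C)OC(=O)Oc1c(C=O)c(OCc2ccccc2)cc2c1CC[C@@H](c1ccccc1)O2
F4 | step 20 | (2S)-7-(benzyloxy)-6-(hydroxymethyl)-2-phenylchroman-5-yl tert-butyl carbonate | CC(C)(C)OC(=O)Oc1c(CO)c(OCc2ccccc2)cc2c1CC[C@@H](c1ccccc1)O2
F5 | step 20 | (2S)-7-(benzyloxy)-6-{3-[(1S)-3-{4-[(tert-butyldimethylsilyl)oxy]-2-methoxycyclobut-1-en-1-yl}-1-phenylpropoxy]prop-2-yn-1-yl}-2-phenylchroman-5-ol | CC(C)(C)[Si](C)(C)OC1CC(OC)=C1CC[C@@H](c1ccccc1)OC#CCc1c(OCc2ccccc2)cc2c(c1O)CC[C@@H](c1ccccc1)O2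
F6 | step 7 | {(1S)-1-[(E)-1,2-dichlorovinyloxy]-3-(2,4,4-trimethoxycyclobut-1-en-1-yl)propyl}benzene | COC1=C(CC[C@@H](c2ccccc2)O/C(Cl)=C\Cl)C(OC)(OC)C1
F7 | step 7 | (2S)-7-(benzyloxy)-5-methoxy-2-phenyl-6-{3-[(1S)-1-phenyl-3-(2,4,4-trimethoxycyclobut-1-en-1-yl)propoxy]prop-2-yn-1-yl}chromane | COC1=C(CC[C@@H](c2ccccc2)OC#CCc2c(OCc3ccccc3)cc3c(c2OC)CC[C@@H](c2ccccc2)O3)C(OC)(OC)C1
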